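## Retrosynthetic overview

1. Target 26 ⇐ pentabenzyl ether 25 by global hydrogenolysis.
2. Upper trans-3,4-diarylchroman: O1–C2 by Mitsunobu closure; C3–C4 with both stereocentres by aminocatalytic addition of arylacetaldehyde 21 to the o-quinone methide from benzhydrol 17. This replaces the biomimetic C4–aryl Friedel–Crafts coupling of two isoflavans.
3. 17 ⇐ aryllithium from lower isoflavan bromide 15 + salicylaldehyde 9, so the hindered C4–aryl bond is made early as a plain carbonyl addition.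
4. Lower (R)-isoflavan 15 ⇐ the same aminocatalytic o-quinone methide annulation (arylacetaldehyde 8 + sulfone 11), then Mitsunobu closure.
5. Central ring 8 ⇐ 2-bromo-3-methoxybenzaldehyde 1 by sterically controlled Ir C–H borylation/oxidation. Ring order: lower pyran first, upper pyran last.

Assumption: the SMILES is taken as drawn (upper chroman 3R,4S, i.e. 3,4-trans; lower chroman 3R); compounds 1, 9, 18 and all unnumbered reagents are treated as commercial.

## Route

Step 1
Reactants: 1 2-bromo-3-methoxybenzaldehyde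
Product: 2 2-bromo-1-(dimethoxymethyl)-3-methoxybenzene
Conditions: HC(OMe)3, p-TsOH·H2O (2 mol %), MeOH, rt
Reagents that add atoms: trimethyl orthoformate, COC(OC)OC; methanol, CO
Why: Acid-catalysed acetalisation masks the aldehyde, which would otherwise be reduced or borylated under the Ir/boron conditions of step 2; no stereocentre.

Step 2
Reactants: 2 2-bromo-1-(dimethoxymethyl)-3-methoxybenzene
Product: 5 2-bromo-5-hydroxy-3-methoxybenzaldehyde, via arylboronate 3 (not isolated), via phenol acetal 4 (not isolated)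
Conditions: [Ir(OMe)(cod)]2 (1.5 mol %), dtbpy (3 mol %), B2pin2, THF, 80 °C; then NaOH, 30% H2O2, 0 °C; then 2 M HCl, rt
Reagents that add atoms: bis(pinacolato)diboron, CC1(C)OB(OC1(C)C)B1OC(C)(C)C(C)(C)O1 (Bpin of 3 only); hydrogen peroxide, OO (phenol O); water, O (aldehyde O)
Why: Sterically governed Ir-catalysed aromatic C–H borylation attacks only C5, the single ring C–H without an ortho substituent (C–Br is tolerated), and boronate oxidation plus acetal hydrolysis gives the phenol para to bromine with the two ring oxygens already differentiated.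

Step 3
Reactants: 5 2-bromo-5-hydroxy-3-methoxybenzaldehyde
Product: 6 5-(benzyloxy)-2-bromo-3-methoxybenzaldehyde
Conditions: BnBr, K2CO3, DMF, rt
Reagents that add atoms: benzyl bromide, BrCc1ccccc1
Why: Williamson etherification of the only phenol; the benzyl ether survives every later step up to the final hydrogenolysis.

Step 4
Reactants: 6 5-(benzyloxy)-2-bromo-3-methoxybenzaldehyde
Product: 7 5-(benzyloxy)-2-bromo-1-methoxy-3-(2-methoxyethenyl)benzene (E/Z mixture)
Conditions: Ph3P(CH2OMe)Cl, KOt-Bu, THF, 0 °C → rt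
Reagents that add atoms: (methoxymethyl)triphenylphosphonium chloride, COC[P+](c1ccccc1)(c1ccccc1)c1ccccc1.[Cl-]
Why: Wittig methoxymethylenation of a non-enolisable aldehyde gives the enol ether for one-carbon homologation; the alkene geometry is irrelevant.

Step 5
Reactants: 7 5-(benzyloxy)-2-bromo-1-methoxy-3-(2-methoxyethenyl)benzene
Product: 8 2-[5-(benzyloxy)-2-bromo-3-methoxyphenyl]acetaldehyde
Conditions: 2 M HCl, THF, 50 °C; used crude
Reagents that add atoms: water, O
Why: Acid hydrolysis of the enol ether gives the arylacetaldehyde, while benzyl ether and aryl bromide are inert to dilute acid.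

Step 6
Reactants: 9 4-(benzyloxy)-2-hydroxybenzaldehyde
Product: 10 5-(benzyloxy)-2-(hydroxymethyl)phenol
Conditions: NaBH4, MeOH, 0 °C
Reagents that add atoms: none
Why: Borohydride reduction of the aldehyde gives the salicyl alcohol; no stereocentre.

Step 7
Reactants: 10 5-(benzyloxy)-2-(hydroxymethyl)phenol
Product: 11 5-(benzyloxy)-2-{[(4-methylphenyl)sulfonyl]methyl}phenol
Conditions: TolSO2Na, HCO2H/H2O, rt
Reagents that add atoms: sodium p-toluenesulfinate, Cc1ccc(cc1)S(=O)[O-].[Na+]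
Why: SN1-type substitution through the para-alkoxy-stabilised o-quinone methide, trapped at sulfur by sulfinate, gives a bench-stable o-quinone methide precursor.

Step 8
Reactants: 8 2-[5-(benzyloxy)-2-bromo-3-methoxyphenyl]acetaldehyde; 11 5-(benzyloxy)-2-{[(4-methylphenyl)sulfonyl]methyl}phenol
Product: 14 (2R)-2-[5-(benzyloxy)-2-bromo-3-methoxyphenyl]-3-[4-(benzyloxy)-2-hydroxyphenyl]propan-1-ol, via o-quinone methide 12 (not isolated), via lactol 13 (not isolated)
Conditions: (R)-α,α-diphenylprolinol TMS ether (20 mol %), K2CO3, CH2Cl2, 0 °C; then NaBH4, MeOH, 0 °C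
Reagents that add atoms: none
Why: Base releases o-quinone methide 12 from the sulfone, the E-enamine of 8 adds through the face left open by the (R)-diarylprolinol silyl ether (enamine Michael addition/hemiacetalisation), which sets the α-carbon as R, and immediate borohydride reduction of lactol 13 removes the racemisation-prone α-aryl aldehyde.

Step 9
Reactants: 14 (2R)-2-[5-(benzyloxy)-2-bromo-3-methoxyphenyl]-3-[4-(benzyloxy)-2-hydroxyphenyl]propan-1-ol
Product: 15 (3R)-7-(benzyloxy)-3-[5-(benzyloxy)-2-bromo-3-methoxyphenyl]-3,4-dihydro-2H-chromene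
Conditions: PPh3, DIAD, THF, 0 °C → rt
Reagents that add atoms: none
Why: Intramolecular Mitsunobu etherification (phenol onto the activated primary alcohol, 6-exo) closes the lower pyran without touching the stereocentre.

Step 10
Reactants: 15 (3R)-7-(benzyloxy)-3-[5-(benzyloxy)-2-bromo-3-methoxyphenyl]-3,4-dihydro-2H-chromene; 9 4-(benzyloxy)-2-hydroxybenzaldehyde
Product: 17 [4-(benzyloxy)-2-hydroxyphenyl]{4-(benzyloxy)-2-[(3R)-7-(benzyloxy)-3,4-dihydro-2H-chromen-3-yl]-6-methoxyphenyl}methanol (both carbinol epimers), via aryllithium 16 (not isolated)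
Conditions: t-BuLi (2.1 equiv), THF, −78 °C; then lithium phenoxide of 9 (9 + LiHMDS), −78 → 0 °C; aq NH4Cl
Reagents that add atoms: tert-butyllithium, [Li]C(C)(C)C (Li of 16 only)
Why: Bromine–lithium exchange gives the OMe-chelated aryllithium, whose 1,2-addition to the pre-deprotonated salicylaldehyde forms the hindered C4–aryl bond; the carbinol configuration is irrelevant because it is ionised in step 14.

Step 11
Reactants: 18 2,3-dihydroxy-4-methoxybenzaldehyde
Product: 19 2,3-bis(benzyloxy)-4-methoxybenzaldehyde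
Conditions: BnBr (2.5 equiv), K2CO3, DMF, 60 °C
Reagents that add atoms: benzyl bromide, BrCc1ccccc1
Why: Double Williamson etherification protects the catechol, with heat driving the hydrogen-bonded 2-OH.

Step 12
Reactants: 19 2,3-bis(benzyloxy)-4-methoxybenzaldehyde
Product: 20 2,3-bis(benzyloxy)-1-methoxy-4-(2-methoxyethenyl)benzene (E/Z mixture)
Conditions: Ph3P(CH2OMe)Cl, KOt-Bu, THF, 0 °C → rt
Reagents that add atoms: (methoxymethyl)triphenylphosphonium chloride, COC[P+](c1ccccc1)(c1ccccc1)c1ccccc1.[Cl-]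
Why: Wittig methoxymethylenation, as in step 4.

Step 13
Reactants: 20 2,3-bis(benzyloxy)-1-methoxy-4-(2-methoxyethenyl)benzene
Product: 21 2-[2,3-bis(benzyloxy)-4-methoxyphenyl]acetaldehyde
Conditions: 2 M HCl, THF, 50 °C; used crude
Reagents that add atoms: water, O
Why: Enol ether hydrolysis to the homologated arylacetaldehyde, as in step 5.

Step 14
Reactants: 17 [4-(benzyloxy)-2-hydroxyphenyl]{4-(benzyloxy)-2-[(3R)-7-(benzyloxy)-3,4-dihydro-2H-chromen-3-yl]-6-methoxyphenyl}methanol; 21 2-[2,3-bis(benzyloxy)-4-methoxyphenyl]acetaldehyde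
Product: 24 (2R,3S)-3-[4-(benzyloxy)-2-hydroxyphenyl]-3-{4-(benzyloxy)-2-[(3R)-7-(benzyloxy)-3,4-dihydro-2H-chromen-3-yl]-6-methoxyphenyl}-2-[2,3-bis(benzyloxy)-4-methoxyphenyl]propan-1-ol, via o-quinone methide 22 (not isolated), via lactol 23 (not isolated)
Conditions: 21 (2 equiv), (R)-α,α-diphenylprolinol TMS ether (20 mol %), (PhO)2PO2H (20 mol %), CHCl3, 0 °C → rt; then NaBH4, MeOH, 0 °C
Reagents that add atoms: none
Why: Proposed new method: acid-promoted dehydration of the doubly donor-stabilised benzhydrol 17 gives o-quinone methide 22 (its twisted central aryl leaves the OMe-flanked face open), the enamine of 21 with the (R)-catalyst attacks through its unshielded face in the usual synclinal topology so that one C–C bond formation sets C3 (R) and C4 (S) trans, and the phenol closes lactol 23 before in situ NaBH4 reduction; the closest known chemistry is diarylprolinol-silyl-ether-catalysed enamine Michael addition/hemiacetalisation with in situ o-quinone methides and SN1-type aminocatalytic α-alkylation of aldehydes with benzhydrols.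

Step 15
Reactants: 24 (2R,3S)-3-[4-(benzyloxy)-2-hydroxyphenyl]-3-{4-(benzyloxy)-2-[(3R)-7-(benzyloxy)-3,4-dihydro-2H-chromen-3-yl]-6-methoxyphenyl}-2-[2,3-bis(benzyloxy)-4-methoxyphenyl]propan-1-ol
Product: 25 (3R,4S)-7-(benzyloxy)-4-{4-(benzyloxy)-2-[(3R)-7-(benzyloxy)-3,4-dihydro-2H-chromen-3-yl]-6-methoxyphenyl}-3-[2,3-bis(benzyloxy)-4-methoxyphenyl]-3,4-dihydro-2H-chromene
Conditions: PPh3, DIAD, THF (0.01 M), 0 °C → rt
Reagents that add atoms: none
Why: Intramolecular Mitsunobu etherification closes the upper pyran at the primary carbon, so neither C3 nor C4 is touched and the trans relationship is kept.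

Step 16
Reactants: 25 (3R,4S)-7-(benzyloxy)-4-{4-(benzyloxy)-2-[(3R)-7-(benzyloxy)-3,4-dihydro-2H-chromen-3-yl]-6-methoxyphenyl}-3-[2,3-bis(benzyloxy)-4-methoxyphenyl]-3,4-dihydro-2H-chromene
Product: 26 (3R,4S)-3-(2,3-dihydroxy-4-methoxyphenyl)-4-{4-hydroxy-2-[(3R)-7-hydroxy-3,4-dihydro-2H-chromen-3-yl]-6-methoxyphenyl}-3,4-dihydro-2H-chromen-7-ol (CNP0227211.1)
Conditions: H2 (1 atm), 10% Pd/C, EtOAc/MeOH, rt, work-up under argon
Reagents that add atoms: none
Why: Catalytic hydrogenolysis removes all five benzyl ethers, while the methyl ethers, the chroman C–O bonds and the heteroatom-free C4–H benzylic centre are inert, so no stereocentre is affected.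

## Compound list

1 | 2-bromo-3-methoxybenzaldehyde | COc1cccc(C=O)c1Br | starting material
2 | 2-bromo-1-(dimethoxymethyl)-3-methoxybenzene | COc1cccc(C(OC)OC)c1Br | intermediate
3 | 2-[4-bromo-3-(dimethoxymethyl)-5-methoxyphenyl]-4,4,5,5-tetramethyl-1,3,2-dioxaborolane (not isolated) | COc1cc(B2OC(C)(C)C(C)(C)O2)cc(C(OC)OC)c1Br | intermediate
4 | 4-bromo-3-(dimethoxymethyl)-5-methoxyphenol (not isolated) | COc1cc(O)cc(C(OC)OC)c1Br | intermediate
5 | 2-bromo-5-hydroxy-3-methoxybenzaldehyde | COc1cc(O)cc(C=O)c1Br | intermediate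
6 | 5-(benzyloxy)-2-bromo-3-methoxybenzaldehyde | COc1cc(OCc2ccccc2)cc(C=O)c1Br | intermediate
7 | 5-(benzyloxy)-2-bromo-1-methoxy-3-(2-methoxyethenyl)benzene, E/Z mixture | COC=Cc1cc(OCc2ccccc2)cc(OC)c1Br | intermediate
8 | 2-[5-(benzyloxy)-2-bromo-3-methoxyphenyl]acetaldehyde | COc1cc(OCc2ccccc2)cc(CC=O)c1Br | intermediate
9 | 4-(benzyloxy)-2-hydroxybenzaldehyde | O=Cc1ccc(OCc2ccccc2)cc1O | starting material
10 | 5-(benzyloxy)-2-(hydroxymethyl)phenol | OCc1ccc(OCc2ccccc2)cc1O | intermediate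
11 | 5-(benzyloxy)-2-{[(4-methylphenyl)sulfonyl]methyl}phenol | Cc1ccc(cc1)S(=O)(=O)Cc1ccc(OCc2ccccc2)cc1O | intermediate
12 | 3-(benzyloxy)-6-methylidenecyclohexa-2,4-dien-1-one (not isolated) | C=C1C=CC(OCc2ccccc2)=CC1=O | intermediate
13 | (3R)-7-(benzyloxy)-3-[5-(benzyloxy)-2-bromo-3-methoxyphenyl]-3,4-dihydro-2H-chromen-2-ol, C2 anomers (not isolated) | COc1cc(OCc2ccccc2)cc([C@H]2Cc3ccc(OCc4ccccc4)cc3OC2O)c1Br | intermediate
14 | (2R)-2-[5-(benzyloxy)-2-bromo-3-methoxyphenyl]-3-[4-(benzyloxy)-2-hydroxyphenyl]propan-1-ol | COc1cc(OCc2ccccc2)cc([C@H](CO)Cc2ccc(OCc3ccccc3)cc2O)c1Br | intermediate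
15 | (3R)-7-(benzyloxy)-3-[5-(benzyloxy)-2-bromo-3-methoxyphenyl]-3,4-dihydro-2H-chromene | COc1cc(OCc2ccccc2)cc([C@@H]2COc3cc(OCc4ccccc4)ccc3C2)c1Br | intermediate
16 | {4-(benzyloxy)-2-[(3R)-7-(benzyloxy)-3,4-dihydro-2H-chromen-3-yl]-6-methoxyphenyl}lithium (not isolated) | COc1cc(OCc2ccccc2)cc([C@@H]2COc3cc(OCc4ccccc4)ccc3C2)c1[Li] | intermediate
17 | [4-(benzyloxy)-2-hydroxyphenyl]{4-(benzyloxy)-2-[(3R)-7-(benzyloxy)-3,4-dihydro-2H-chromen-3-yl]-6-methoxyphenyl}methanol, both carbinol epimers | COc1cc(OCc2ccccc2)cc([C@@H]2COc3cc(OCc4ccccc4)ccc3C2)c1C(O)c1ccc(OCc2ccccc2)cc1O | intermediate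
18 | 2,3-dihydroxy-4-methoxybenzaldehyde | COc1ccc(C=O)c(O)c1O | starting material
19 | 2,3-bis(benzyloxy)-4-methoxybenzaldehyde | COc1ccc(C=O)c(OCc2ccccc2)c1OCc1ccccc1 | intermediate
20 | 2,3-bis(benzyloxy)-1-methoxy-4-(2-methoxyethenyl)benzene, E/Z mixture | COC=Cc1ccc(OC)c(OCc2ccccc2)c1OCc1ccccc1 | intermediate
21 | 2-[2,3-bis(benzyloxy)-4-methoxyphenyl]acetaldehyde | COc1ccc(CC=O)c(OCc2ccccc2)c1OCc1ccccc1 | intermediate
22 | 3-(benzyloxy)-6-({4-(benzyloxy)-2-[(3R)-7-(benzyloxy)-3,4-dihydro-2H-chromen-3-yl]-6-methoxyphenyl}methylidene)cyclohexa-2,4-dien-1-one (not isolated) | COc1cc(OCc2ccccc2)cc([C@@H]2COc3cc(OCc4ccccc4)ccc3C2)c1C=C1C=CC(OCc2ccccc2)=CC1=O | intermediate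
23 | (3R,4S)-7-(benzyloxy)-4-{4-(benzyloxy)-2-[(3R)-7-(benzyloxy)-3,4-dihydro-2H-chromen-3-yl]-6-methoxyphenyl}-3-[2,3-bis(benzyloxy)-4-methoxyphenyl]-3,4-dihydro-2H-chromen-2-ol, C2 anomers (not isolated) | COc1ccc([C@@H]2C(O)Oc3cc(OCc4ccccc4)ccc3[C@H]2c2c(OC)cc(OCc3ccccc3)cc2[C@@H]2COc3cc(OCc4ccccc4)ccc3C2)c(OCc2ccccc2)c1OCc1ccccc1 | intermediate
24 | (2R,3S)-3-[4-(benzyloxy)-2-hydroxyphenyl]-3-{4-(benzyloxy)-2-[(3R)-7-(benzyloxy)-3,4-dihydro-2H-chromen-3-yl]-6-methoxyphenyl}-2-[2,3-bis(benzyloxy)-4-methoxyphenyl]propan-1-ol | COc1ccc([C@H](CO)[C@@H](c2ccc(OCc3ccccc3)cc2O)c2c(OC)cc(OCc3ccccc3)cc2[C@@H]2COc3cc(OCc4ccccc4)ccc3C2)c(OCc2ccccc2)c1OCc1ccccc1 | intermediate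
25 | (3R,4S)-7-(benzyloxy)-4-{4-(benzyloxy)-2-[(3R)-7-(benzyloxy)-3,4-dihydro-2H-chromen-3-yl]-6-methoxyphenyl}-3-[2,3-bis(benzyloxy)-4-methoxyphenyl]-3,4-dihydro-2H-chromene | COc1ccc([C@@H]2COc3cc(OCc4ccccc4)ccc3[C@H]2c2c(OC)cc(OCc3ccccc3)cc2[C@@H]2COc3cc(OCc4ccccc4)ccc3C2)c(OCc2ccccc2)c1OCc1ccccc1 | intermediate
26 | (3R,4S)-3-(2,3-dihydroxy-4-methoxyphenyl)-4-{4-hydroxy-2-[(3R)-7-hydroxy-3,4-dihydro-2H-chromen-3-yl]-6-methoxyphenyl}-3,4-dihydro-2H-chromen-7-ol | COc1ccc([C@@H]2COc3cc(O)ccc3[C@H]2c2c(OC)cc(O)cc2[C@@H]2COc3cc(O)ccc3C2)c(O)c1O | target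

## Summary and fallbacks

Total step count: 16. Longest linear sequence: 11 steps (1, 2, 3, 4, 5, 8, 9, 10, 14, 15, 16).

The three steps most likely to fail:

**Step 14 (key annulation).** The C3–C4 bond is formed between an ortho-substituted enamine and a quinone methide carrying a di-ortho-substituted aryl, so conversion and C4 facial control are both at risk. The fallback moves the C3–C4 bond formation to an auxiliary-controlled aldol reaction and closes the ring at C4–C4a instead. It sets out from 15 and 21. Compound 15 is lithiated as in step 10 and quenched with DMF to give aldehyde F1. Compound 21 is oxidised (NaClO2, NaH2PO4, 2-methyl-2-butene) to arylacetic acid F2, which is coupled (PivCl, Et3N, LiCl) with (S)-4-benzyloxazolidin-2-one to N-acyloxazolidinone F3. Evans boron aldol reaction of F3 with F1 (Bu2BOTf, i-Pr2NEt, −78 °C) gives syn-aldol adduct F4 with the α-carbon in the configuration that becomes C3 (R). LiBH4 removes the auxiliary to give 1,3-diol F5. Mitsunobu etherification of its primary hydroxyl with commercial 3-(benzyloxy)phenol gives aryl ether F6. BF3·OEt2 (CH2Cl2, −40 °C) then ionises the benzylic alcohol, and the resorcinol ring closes para to its benzyloxy group (intramolecular Friedel–Crafts alkylation, trans to the C3 aryl), returning to the route at 25.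

**Step 8 (lower annulation).** The new α-aryl stereocentre can racemise through the open hydroxy-aldehyde, and the unsubstituted quinone methide can oligomerise. The fallback sets the stereocentre by asymmetric hydrogenation instead. It sets out from 8 and 11. The same addition run with achiral pyrrolidine and K2CO3 gives racemic lactol F7. Dehydration (cat. TsOH, toluene, 4 Å MS) gives 4H-chromene F8. Ir-catalysed asymmetric hydrogenation of this cyclic enol ether (Ir–phosphinooxazoline N,P catalyst, H2 50 bar, CH2Cl2, ligand enantiomer chosen to deliver 3R; aryl bromide and benzyl ethers are tolerated) returns to the route at 15.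

**Step 10 (aryllithium addition).** The di-ortho-substituted aryllithium must add to a phenoxide-deactivated aldehyde. The fallback reverses the polarity. It sets out from 15, which is lithiated and quenched with DMF to aldehyde F1. Aldehyde F1 is condensed with 3-(benzyloxy)phenol and phenylboronic acid (cat. EtCO2H, toluene, reflux, Dean–Stark; boron-templated ortho-specific hydroxyalkylation of the phenol) to benzodioxaborin F9. Transesterification with propane-1,3-diol frees the o-hydroxybenzhydrol, returning to the route at 17.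

## Further compounds

F1 | step 14 | 4-(benzyloxy)-2-[(3R)-7-(benzyloxy)-3,4-dihydro-2H-chromen-3-yl]-6-methoxybenzaldehyde | COc1cc(OCc2ccccc2)cc([C@@H]2COc3cc(OCc4ccccc4)ccc3C2)c1C=O
F2 | step 14 | [2,3-bis(benzyloxy)-4-methoxyphenyl]acetic acid | COc1ccc(CC(=O)O)c(OCc2ccccc2)c1OCc1ccccc1
F3 | step 14 | (4S)-4-benzyl-3-{[2,3-bis(benzyloxy)-4-methoxyphenyl]acetyl}-1,3-oxazolidin-2-one | COc1ccc(CC(=O)N2C(=O)OC[C@@H]2Cc2ccccc2)c(OCc2ccccc2)c1OCc1ccccc1
F4 | step 14 | (4S)-4-benzyl-3-[(2S,3S)-3-{4-(benzyloxy)-2-[(3R)-7-(benzyloxy)-3,4-dihydro-2H-chromen-3-yl]-6-methoxyphenyl}-2-[2,3-bis(benzyloxy)-4-methoxyphenyl]-3-hydroxypropanoyl]-1,3-oxazolidin-2-one | COc1ccc([C@H](C(=O)N2C(=O)OC[C@@H]2Cc2ccccc2)[C@H](O)c2c(OC)cc(OCc3ccccc3)cc2[C@@H]2COc3cc(OCc4ccccc4)ccc3C2)c(OCc2ccccc2)c1OCc1ccccc1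
F5 | step 14 | (1S,2R)-1-{4-(benzyloxy)-2-[(3R)-7-(benzyloxy)-3,4-dihydro-2H-chromen-3-yl]-6-methoxyphenyl}-2-[2,3-bis(benzyloxy)-4-methoxyphenyl]propane-1,3-diol | COc1ccc([C@H](CO)[C@H](O)c2c(OC)cc(OCc3ccccc3)cc2[C@@H]2COc3cc(OCc4ccccc4)ccc3C2)c(OCc2ccccc2)c1OCc1ccccc1
F6 | step 14 | (1S,2R)-3-[3-(benzyloxy)phenoxy]-1-{4-(benzyloxy)-2-[(3R)-7-(benzyloxy)-3,4-dihydro-2H-chromen-3-yl]-6-methoxyphenyl}-2-[2,3-bis(benzyloxy)-4-methoxyphenyl]propan-1-ol | COc1ccc([C@H](COc2cccc(OCc3ccccc3)c2)[C@H](O)c2c(OC)cc(OCc3ccccc3)cc2[C@@H]2COc3cc(OCc4ccccc4)ccc3C2)c(OCc2ccccc2)c1OCc1ccccc1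
F7 | step 8 | racemic 7-(benzyloxy)-3-[5-(benzyloxy)-2-bromo-3-methoxyphenyl]-3,4-dihydro-2H-chromen-2-ol | COc1cc(OCc2ccccc2)cc(C2Cc3ccc(OCc4ccccc4)cc3OC2O)c1Br
F8 | step 8 | 7-(benzyloxy)-3-[5-(benzyloxy)-2-bromo-3-methoxyphenyl]-4H-chromene | COc1cc(OCc2ccccc2)cc(C2=COc3cc(OCc4ccccc4)ccc3C2)c1Br
F9 | step 10 | 7-(benzyloxy)-4-{4-(benzyloxy)-2-[(3R)-7-(benzyloxy)-3,4-dihydro-2H-chromen-3-yl]-6-methoxyphenyl}-2-phenyl-4H-1,3,2-benzodioxaborinine (both C4 epimers) | COc1cc(OCc2ccccc2)cc([C@@H]2COc3cc(OCc4ccccc4)ccc3C2)c1C1OB(c2ccccc2)Oc2cc(OCc3ccccc3)ccc21
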